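Abbreviations: PMB = 4-methoxybenzyl, TBS = tert-butyldimethylsilyl, TES = triethylsilyl, H2IMes = 1,3-dimesitylimidazolidin-2-ylidene, tBu-PHOX = 4-tert-butyl-2-[2-(diphenylphosphanyl)phenyl]-4,5-dihydro-1,3-oxazole.

## Analysis of the target

The target is a cyclohexene (ring A) trans-fused to an α-methylene-γ-butyrolactone (ring B) and carries three further esters. Ring A is numbered C1 (alkene carbon with the CH2O methacrylate), C2 (alkene carbon with the side chain), C3 (CH–OAc), C4 (fusion CH bonded to the lactone α-carbon Cα), C5 (fusion CH–O) and C6 (CH2); C1′ is the chain carbon CH(CH3) on C2, followed by three CH2 groups and the primary acetate. There are four stereocentres: C3 (S), C4 (S) and C5 (R) are contiguous, with C3–O cis to C4–Cα and C4–Cα trans to C5–O, while C1′ (S) lies outside the ring on a tetrasubstituted alkene with no rigid link to the ring stereocentres. The sensitive groups are the α-methylene lactone (a Michael acceptor), the polymerisable methacrylate, two acetates (one allylic at C3), and a lactone that can migrate to the C3 oxygen whenever that hydroxyl is free, because it is cis to C4–Cα. The difficulties are the C1=C2 alkene with four different carbon substituents flanked by stereocentres at C3 and C1′, three oxygens that must end with two kinds of acyl group, and the fact that no strongly basic step is possible once the esters are in place. The strategy rests on one feature: the unit C1=C2–C1′H(CH3) is the dihydro form of the diene C1=C2–C1′=CH2, and that diene is what enyne metathesis of an internal alkyne C2≡C1′ with a 1,1-disubstituted alkene at C1 produces, the ring itself fixing the alkene geometry.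

## Retrosynthetic reasoning

Acyl groups (26 ⇒ 25 ⇒ 24 ⇒ 23 ⇒ 22). The three exocyclic acyl–oxygen bonds are cut first, because none of them survives enolate chemistry. The methacrylate differs from the two acetates, so the C1 hydroxymethyl oxygen must be unmasked on its own: 26 comes from allylic alcohol 25, and 25 from PMB ether 24. The C3 and chain oxygens receive the same acyl group and can be freed together: 24 comes from diol 23, and 23 from bis-silyl ether 22.

Exocyclic methylene of ring B (22 ⇒ 21 ⇒ 20 ⇒ 19). The Cα=CH2 bond is cut next. The Michael acceptor must come after the hydrogenation that sets C1′, which would reduce it, and before any ester. The forward reaction is an enolate Mannich reaction followed by quaternisation and elimination, on a lactone whose only α-protons are on Cα and whose β-carbon C4 carries no leaving group.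

C1′ stereocentre (19 ⇒ 18). Removing H2 across C1′ and its methyl group turns the stereocentre into an exocyclic methylene. This converts a tetrasubstituted alkene with an allylic stereocentre into a 2-substituted 1,3-diene, the retron of enyne metathesis. The forward step must add hydrogen to one face of the 1,1-disubstituted alkene only and leave C1=C2 alone.

Ring A (18 ⇒ 17). The bonds C1=C2 and C1′=CH2 are cut together, giving lactone 17 with two arms: a 2-substituted allyl group on C5 and a silyloxy-alkynyl group on C4. This is the only ring disconnection that creates no stereocentre during ring closure, and the ring enforces the alkene geometry. A cut at C3–C4 or C4–C5 would instead require the tetrasubstituted alkene to be built with defined geometry in an open chain. The forward reaction must start at the alkyne, place the metal on C2 and close the six-membered ring.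

C3 stereocentre (17 ⇒ 16 ⇒ 15). The silyl ether is removed and the C3–H bond is cut to ynone 15. C3 lies outside ring B at this stage, so substrate control would be unreliable, and a catalyst-controlled reduction of the alkynyl ketone is used.

C2–C3 bond (15 ⇒ 14 + 13; 14 from 11; 13 from 12). Cutting between the carbonyl carbon and the alkyne splits the molecule into lactone acid 11, activated as acid chloride 14, and the five-carbon alkyne 13. The forward coupling must acylate the alkyne C–H without touching the lactone, which rules out strongly nucleophilic acetylides.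

Ring B and the C4–C5 bond (11 ⇒ 10 ⇒ 9 ⇒ 8 + 5). The lactone C5–O acyl bond is opened and the C4–C5 bond is cut as an aldol. The trans lactone corresponds to a syn aldol between the succinate imide 8 and aldehyde 5, so both ring-fusion stereocentres come from one auxiliary-controlled step, and the hydroxy ester 9 closes to 10 by itself.

Building blocks (8 ⇒ 6 + 7; 5 ⇒ 4 ⇒ 3 ⇒ 1 + 2). The imide is cut at the N-acyl bond into auxiliary 6 and half-ester chloride 7. Aldehyde 5 is taken back to alcohol 4 so that the isomerisation-prone β,γ-unsaturated aldehyde exists only briefly. Alcohol 4 is cut at the bond to its terminal CH2OH carbon, a one-carbon electrophile added to the allyl chloride 3. Chloride 3 is cut at the ether bond into 1 and the symmetrical dichloride 2.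

## Alternatives that were turned down

Alternative 1: Ring A is cut at C2–C3 and C1–C6 into 3-(benzyloxy)cyclobutanone A1 and the silyl alkyne A2, which already carries C1′.
- Forward key step: a zerovalent nickel catalyst with a chiral phosphine couples the alkyne and the carbonyl group to an oxanickelacycle, β-carbon elimination opens the four-membered ring, and reductive elimination gives cyclohexenone A3 (ketone at C3, silyl group at C1, benzyloxy group at C5).
- For: two ring bonds form in one convergent step, and C1′ arrives as a building-block stereocentre. On C1′ this alternative is stronger than the chosen route, which needs a late face-selective hydrogenation.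
- Against: the unsymmetrical, α-branched alkyne must insert with the branched carbon next to the carbonyl group, and an intermolecular partner must distinguish the two enantiotopic ring bonds of A1; neither is secured.
- Against: A3 is far from the target. C4 is a bare CH2 between the ketone and C5, so attaching Cα means enolising toward C4, where the C5 oxygen is β to the enolate and is expelled, after which the ring aromatises. The silyl group on C1 must still become CH2O, and C3 and C4 must still be set.
- Comparison: the chosen route offers instead a precursor 17 in which C4, C5, Cα and the C1 hydroxymethyl group are in place before ring closure, and ring A needs no redox adjustment afterwards.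

Alternative 2: Ring A is cut at C4–C5 to the open-chain aldehyde allylboronate A4.
- Forward key step: on heating or with a Lewis acid the γ-carbon C4 of the 2-(methoxycarbonyl)allyl boronate adds to the C5 aldehyde through a chair transition state, closing ring A to hydroxy ester A5 and setting C4 and C5.
- For: the allyl shift creates the acrylate methylene, so lactonisation of A5 gives the α-methylene lactone with no enolate chemistry, and the acetates could be installed earlier. On the endgame this alternative is stronger than the chosen route.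
- Against: A4 must hold the tetrasubstituted C1=C2 alkene with defined geometry in an open chain, with C1′ and C3 attached, next to a β,γ-unsaturated aldehyde prone to conjugation and an allylic boronate prone to 1,3-shift.
- Against: the C4/C5 outcome depends on the boronate alkene geometry and on whether the tethered chair is reachable, with the C3 silyloxy group beside the reacting carbon.
- Comparison: the route to A4 is long and its risk is spread over many steps. The chosen route puts the risk in one step on a precursor made by routine chemistry and lets the ring dictate the alkene geometry.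

Alternative 3: Ring A is cut at C3–C4 to the enal A6, which carries a 2-(acetoxymethyl)enoate.
- Forward key step: a triazolium-derived carbene turns the C3 aldehyde into an acyl anion equivalent that adds to C4, and loss of the acetoxy group gives the exocyclic methylene in enone A7.
- For: like alternative 2 it builds the acrylate methylene during ring closure, and the C3 ketone leaves a late reduction that can be steered. On these points it equals or exceeds the chosen route.
- Against: the aldehyde is a fully substituted enal, and carbene adducts of enals react preferentially as homoenolates at the β-carbon (here C1) rather than as acyl anions.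
- Against: in A7 the C4–H is flanked by the ketone and the acrylate, so the basic conditions invite epimerisation and migration of the methylene into conjugation, and the C5 silyloxy group is β to the ketone and can be eliminated toward an aromatic ring.
- Against: A6 again needs the open-chain tetrasubstituted alkene, and the ketone reduction must still give C3–O cis to C4–Cα.
- Comparison: the chosen route forms no stereocentre and no acidic centre in its ring-closing step, and sets C3, C4 and C5 beforehand by auxiliary and catalyst control.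

Key step: step 11

Remark on the chemistry: the sense of the two catalyst-controlled reductions (steps 9 and 12) is assigned by analogy with simple alkynyl ketones and 1,1-disubstituted alkenes; should either prove opposite, the mirror-image catalyst is used and nothing else changes.

## Route

Step 1
Reactants: 1 4-methoxybenzyl alcohol; 2 3-chloro-2-(chloromethyl)prop-1-ene (excess)
Product: 3 2-(chloromethyl)prop-2-en-1-yl 4-methoxybenzyl ether
Conditions: NaH, Bu4NI (cat.), THF/DMF, 0 °C to rt
Reagents that add atoms: none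
Why: Williamson etherification; the sodium alkoxide of 1 displaces one allylic chloride of 2, which is used in excess so that double substitution stays minor.

Step 2
Reactants: 3 2-(chloromethyl)prop-2-en-1-yl 4-methoxybenzyl ether
Product: 4 3-[(PMB-oxy)methyl]but-3-en-1-ol
Conditions: In powder, NaI (cat.), 37% aq. HCHO, THF/H2O, rt
Reagents that add atoms: formaldehyde, C=O
Why: Barbier-type allylation in water; both allyl termini are CH2 groups, so either mode of addition gives the same homoallylic alcohol, and the PMB ether is inert.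

Step 3
Reactants: 4 3-[(PMB-oxy)methyl]but-3-en-1-ol
Product: 5 3-[(PMB-oxy)methyl]but-3-enal
Conditions: Dess–Martin periodinane, CH2Cl2, 0 °C to rt; used crude at once
Reagents that add atoms: none
Why: Dess–Martin oxidation under near-neutral conditions should keep the β,γ-unsaturated aldehyde from moving into conjugation; 5 is not purified.

Step 4
Reactants: 6 (4S)-4-benzyl-1,3-oxazolidin-2-one; 7 methyl 4-chloro-4-oxobutanoate
Product: 8 methyl 4-[(4S)-4-benzyl-2-oxo-1,3-oxazolidin-3-yl]-4-oxobutanoate
Conditions: nBuLi, THF, −78 °C; then 7, −78 to 0 °C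
Reagents that add atoms: none
Why: N-acylation of the lithiated oxazolidinone; the acid chloride reacts far faster than the methyl ester at low temperature.

Step 5
Reactants: 8 methyl 4-[(4S)-4-benzyl-2-oxo-1,3-oxazolidin-3-yl]-4-oxobutanoate; 5 3-[(PMB-oxy)methyl]but-3-enal
Product: 10 (4S)-4-benzyl-3-({(2R,3S)-5-oxo-2-[2-((PMB-oxy)methyl)prop-2-en-1-yl]oxolan-3-yl}carbonyl)-1,3-oxazolidin-2-one, via syn aldol adduct 9 (not isolated)
Conditions: Bu2BOTf, iPr2NEt, CH2Cl2, 0 °C; 5, −78 to 0 °C; pH 7 buffer, MeOH, H2O2; then PPTS (cat.), toluene, 50 °C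
Reagents that add atoms: none
Why: Evans syn aldol; the Z-boron enolate of the imide (the ester is not enolised) reacts through a chair transition state on the face away from the benzyl group and sets C4 and C5 as (3S,4R) in 9. The new hydroxyl then closes onto the methyl ester, and because a syn aldol places the acyl group and the C5 side chain on opposite faces of the five-membered ring, the lactone is trans.

Step 6
Reactants: 10 (4S)-4-benzyl-3-({(2R,3S)-5-oxo-2-[2-((PMB-oxy)methyl)prop-2-en-1-yl]oxolan-3-yl}carbonyl)-1,3-oxazolidin-2-one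
Product: 11 (2R,3S)-5-oxo-2-{2-[(PMB-oxy)methyl]prop-2-en-1-yl}oxolane-3-carboxylic acid
Conditions: LiOH, H2O2, THF/H2O, 0 °C; Na2SO3; HCl to pH 2
Reagents that add atoms: hydrogen peroxide, OO
Why: Imide cleavage by lithium hydroperoxide, which attacks the exocyclic carbonyl selectively; any lactone opened by hydroxide re-closes on acidification since only the γ-lactone can form, and trans is also the stable arrangement at C4.

Step 7
Reactants: 12 pent-4-yn-1-ol
Product: 13 tert-butyl(dimethyl)(pent-4-yn-1-yloxy)silane
Conditions: TBSCl, imidazole, CH2Cl2, rt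
Reagents that add atoms: tert-butyl(chloro)dimethylsilane, CC(C)(C)[Si](C)(C)Cl
Why: Silylation of the primary alcohol; the alkyne C–H is untouched and the TBS ether survives every step up to the fluoride treatment.

Step 8
Reactants: 11 (2R,3S)-5-oxo-2-{2-[(PMB-oxy)methyl]prop-2-en-1-yl}oxolane-3-carboxylic acid; 13 tert-butyl(dimethyl)(pent-4-yn-1-yloxy)silane
Product: 15 (4S,5R)-4-[6-(TBS-oxy)hex-2-ynoyl]-5-{2-[(PMB-oxy)methyl]prop-2-en-1-yl}oxolan-2-one, via acid chloride 14 (not isolated)
Conditions: 1-chloro-N,N,2-trimethylprop-1-en-1-amine, CH2Cl2, 0 °C to rt; then 13, PdCl2(PPh3)2 (cat.), CuI (cat.), Et3N, THF, rt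
Reagents that add atoms: 1-chloro-N,N,2-trimethylprop-1-en-1-amine, CC(C)=C(Cl)N(C)C (chlorine of intermediate 14 only)
Why: Acyl Sonogashira coupling; the chloroenamine makes 14 without HCl (PMB ether, alkene), and the copper acetylide of 13 is acylated via the acylpalladium species under conditions that leave the γ-lactone alone, which a lithium acetylide would not. C4 is epimerisable here, but trans is the stable arrangement.

Step 9
Reactants: 15 (4S,5R)-4-[6-(TBS-oxy)hex-2-ynoyl]-5-{2-[(PMB-oxy)methyl]prop-2-en-1-yl}oxolan-2-one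
Product: 16 (4R,5R)-4-[(1S)-1-hydroxy-6-(TBS-oxy)hex-2-yn-1-yl]-5-{2-[(PMB-oxy)methyl]prop-2-en-1-yl}oxolan-2-one (the ring descriptor changes by priority only)
Conditions: Ru(p-cymene)[(S,S)-TsNCH(Ph)CH(Ph)NH] (cat.), iPrOH, rt
Reagents that add atoms: none
Why: Noyori-type asymmetric transfer hydrogenation of an alkynyl ketone under catalyst control; the (S,S) complex should deliver hydride to the face that gives the (S)-carbinol at C3, the alkynyl group taking the role of the aryl group of aryl ketones. The base-free conditions protect C4 from epimerisation and keep the lactone from migrating to the new hydroxyl.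

Step 10
Reactants: 16 (4R,5R)-4-[(1S)-1-hydroxy-6-(TBS-oxy)hex-2-yn-1-yl]-5-{2-[(PMB-oxy)methyl]prop-2-en-1-yl}oxolan-2-one
Product: 17 (4S,5R)-4-[(1S)-6-(TBS-oxy)-1-(TES-oxy)hex-2-yn-1-yl]-5-{2-[(PMB-oxy)methyl]prop-2-en-1-yl}oxolan-2-one
Conditions: TESCl, imidazole, DMAP (cat.), CH2Cl2, 0 °C
Reagents that add atoms: chlorotriethylsilane, CC[Si](Cl)(CC)CC
Why: Silylation; the TES ether masks the C3 hydroxyl from the ruthenium carbene and the lithium amide, blocks lactone migration, and leaves later together with the TBS group.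

Step 11
Reactants: 17 (4S,5R)-4-[(1S)-6-(TBS-oxy)-1-(TES-oxy)hex-2-yn-1-yl]-5-{2-[(PMB-oxy)methyl]prop-2-en-1-yl}oxolan-2-one
Product: 18 (3aS,4S,7aR)-6-[(PMB-oxy)methyl]-5-[5-(TBS-oxy)pent-1-en-2-yl]-4-(TES-oxy)-3a,4,7,7a-tetrahydro-1-benzofuran-2(3H)-one
Conditions: second-generation Grubbs catalyst RuCl2(=CHPh)(PCy3)(H2IMes) (10 mol%), ethylene (1 atm), toluene, 80 °C
Reagents that add atoms: none
Why: Ring-closing enyne metathesis of a 1,7-enyne, the known ruthenium-catalysed route to 1-alkenylcyclohexenes, here at the demanding end of its scope (internal alkyne, 1,1-disubstituted alkene, tetrasubstituted ring alkene). The ruthenium methylidene kept alive by ethylene adds to the C2≡C1′ alkyne, which is far more accessible than the 1,1-disubstituted alkene; its CH2 bonds to C1′, the alkyne carbon with the unbranched chain, and ruthenium ends on C2 when the ruthenacyclobutene opens to the vinyl carbene Ru=C2–C1′(=CH2). This carbene then meets the tethered C1=CH2 group in a ruthenacyclobutane whose cycloreversion forms C1=C2 and returns the methylidene. Ring A closes in the exo mode with respect to the alkyne (C2 inside, C1′ outside) to a six-membered ring; the endo alternative needs a seven-membered ring with an equally substituted alkene and should be slower. No stereocentre is formed and C3, C4 and C5 are spectators; the trans lactone holds the C3 and C6 arms pseudo-diequatorial, roughly 80° apart, within reach of a six-membered ring. The selectivity needed is alkyne-first initiation with ruthenium on C2 and exo closure; it rests on the four-atom tether, on the size difference between the branched silyloxy-bearing side and the linear side of the alkyne, and on ethylene, which turns any carbene that fails to cyclise into a 2,3-disubstituted butadiene that can still reach 18 by diene metathesis. The TES ether keeps the propargylic oxygen off ruthenium, and the lactone, PMB and silyl ethers are inert to the catalyst.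

Step 12
Reactants: 18 (3aS,4S,7aR)-6-[(PMB-oxy)methyl]-5-[5-(TBS-oxy)pent-1-en-2-yl]-4-(TES-oxy)-3a,4,7,7a-tetrahydro-1-benzofuran-2(3H)-one
Product: 19 (3aS,4S,7aR)-6-[(PMB-oxy)methyl]-5-[(2S)-5-(TBS-oxy)pentan-2-yl]-4-(TES-oxy)-3a,4,7,7a-tetrahydro-1-benzofuran-2(3H)-one
Conditions: [Ir(cod)((S)-tBu-PHOX)][B(3,5-(CF3)2C6H3)4] (cat.), H2 (1 bar), CH2Cl2, rt
Reagents that add atoms: none
Why: Iridium-catalysed asymmetric hydrogenation of an unfunctionalised 1,1-disubstituted alkene; this catalyst class does not reduce the tetrasubstituted C1=C2 bond at 1 bar. C1′ is set by the chiral ligand, which distinguishes the bulky ring-vinyl substituent from the linear CH2 chain, and low pressure limits migration of the terminal double bond before reduction.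

Step 13
Reactants: 19 (3aS,4S,7aR)-6-[(PMB-oxy)methyl]-5-[(2S)-5-(TBS-oxy)pentan-2-yl]-4-(TES-oxy)-3a,4,7,7a-tetrahydro-1-benzofuran-2(3H)-one
Product: 20 (3aS,4S,7aR)-3-[(dimethylamino)methyl]-6-[(PMB-oxy)methyl]-5-[(2S)-5-(TBS-oxy)pentan-2-yl]-4-(TES-oxy)-3a,4,7,7a-tetrahydro-1-benzofuran-2(3H)-one (either epimer at C3 of the lactone)
Conditions: LiN(iPr)2, THF, −78 °C; CH2=NMe2+ I−, −78 °C to rt
Reagents that add atoms: N,N-dimethylmethyleneiminium iodide, C=[N+](C)C.[I-]
Why: Mannich reaction of the lactone lithium enolate with the preformed iminium salt; the only α-protons are on Cα, C4 carries no leaving group so the enolate cannot eliminate, and silyl and PMB ethers tolerate the amide base. The new centre is erased in step 14.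

Step 14
Reactants: 20 (3aS,4S,7aR)-3-[(dimethylamino)methyl]-6-[(PMB-oxy)methyl]-5-[(2S)-5-(TBS-oxy)pentan-2-yl]-4-(TES-oxy)-3a,4,7,7a-tetrahydro-1-benzofuran-2(3H)-one
Product: 22 (3aS,4S,7aR)-3-methylidene-6-[(PMB-oxy)methyl]-5-[(2S)-5-(TBS-oxy)pentan-2-yl]-4-(TES-oxy)-3a,4,7,7a-tetrahydro-1-benzofuran-2(3H)-one, via trimethylammonium iodide 21 (not isolated)
Conditions: MeI, MeOH, rt; then NaHCO3 (aq.), CH2Cl2, rt
Reagents that add atoms: iodomethane, CI (methyl group and iodide of intermediate 21 only)
Why: N-methylation followed by base-induced Hofmann-type (E1cB) loss of trimethylamine gives the exocyclic α-methylene lactone; NaHCO3 is too weak to epimerise C4 or move the methylene into the ring.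

Step 15
Reactants: 22 (3aS,4S,7aR)-3-methylidene-6-[(PMB-oxy)methyl]-5-[(2S)-5-(TBS-oxy)pentan-2-yl]-4-(TES-oxy)-3a,4,7,7a-tetrahydro-1-benzofuran-2(3H)-one
Product: 23 (3aR,4S,7aR)-4-hydroxy-5-[(2S)-5-hydroxypentan-2-yl]-3-methylidene-6-[(PMB-oxy)methyl]-3a,4,7,7a-tetrahydro-1-benzofuran-2(3H)-one (the 3a descriptor changes by priority only)
Conditions: HF·pyridine, pyridine, THF, 0 °C
Reagents that add atoms: none
Why: Fluoride-mediated desilylation; buffered HF·pyridine should remove TES and TBS without touching the PMB ether, the Michael acceptor or the allylic C3–O bond. It is kept cold and short, and 23 is acetylated at once, because the freed C3 hydroxyl is cis to C4–Cα and could take over the lactone carbonyl.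

Step 16
Reactants: 23 (3aR,4S,7aR)-4-hydroxy-5-[(2S)-5-hydroxypentan-2-yl]-3-methylidene-6-[(PMB-oxy)methyl]-3a,4,7,7a-tetrahydro-1-benzofuran-2(3H)-one
Product: 24 (4S)-4-{(3aS,4S,7aR)-4-acetoxy-3-methylidene-2-oxo-6-[(PMB-oxy)methyl]-2,3,3a,4,7,7a-hexahydro-1-benzofuran-5-yl}pentyl acetate
Conditions: Ac2O, pyridine, DMAP (cat.), CH2Cl2, 0 °C to rt
Reagents that add atoms: acetic anhydride, CC(=O)OC(C)=O
Why: DMAP-catalysed acetylation of both hydroxyls; the hindered pseudoaxial C3 hydroxyl needs the nucleophilic catalyst, and O-acetylation should be much faster than lactone migration.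

Step 17
Reactants: 24 (4S)-4-{(3aS,4S,7aR)-4-acetoxy-3-methylidene-2-oxo-6-[(PMB-oxy)methyl]-2,3,3a,4,7,7a-hexahydro-1-benzofuran-5-yl}pentyl acetate
Product: 25 (4S)-4-[(3aS,4S,7aR)-4-acetoxy-6-(hydroxymethyl)-3-methylidene-2-oxo-2,3,3a,4,7,7a-hexahydro-1-benzofuran-5-yl]pentyl acetate
Conditions: DDQ, CH2Cl2/pH 7 buffer, 0 °C
Reagents that add atoms: none
Why: Oxidative cleavage of the PMB ether by benzylic hydride abstraction and hydrolysis; acetates and the α-methylene lactone are stable, and a small excess of oxidant at 0 °C limits oxidation of the freed allylic alcohol.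

Step 18
Reactants: 25 (4S)-4-[(3aS,4S,7aR)-4-acetoxy-6-(hydroxymethyl)-3-methylidene-2-oxo-2,3,3a,4,7,7a-hexahydro-1-benzofuran-5-yl]pentyl acetate
Product: 26 [(3aS,4S,7aR)-4-acetoxy-5-[(2S)-5-acetoxypentan-2-yl]-3-methylidene-2-oxo-2,3,3a,4,7,7a-hexahydro-1-benzofuran-6-yl]methyl 2-methylprop-2-enoate
Conditions: methacryloyl chloride, Et3N, DMAP (cat.), BHT (cat.), CH2Cl2, 0 °C
Reagents that add atoms: methacryloyl chloride, C=C(C)C(=O)Cl
Why: DMAP-catalysed acylation of the only remaining hydroxyl; the cold, brief reaction with a radical inhibitor guards both acrylate-type groups against polymerisation.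

## Compound list

1 | 4-methoxybenzyl alcohol | COc1ccc(CO)cc1 | starting material
2 | 3-chloro-2-(chloromethyl)prop-1-ene | C=C(CCl)CCl | starting material
3 | 2-(chloromethyl)prop-2-en-1-yl 4-methoxybenzyl ether | COc1ccc(COCC(=C)CCl)cc1 | intermediate
4 | 3-[(PMB-oxy)methyl]but-3-en-1-ol | COc1ccc(COCC(=C)CCO)cc1 | intermediate
5 | 3-[(PMB-oxy)methyl]but-3-enal | COc1ccc(COCC(=C)CC=O)cc1 | intermediate
6 | (4S)-4-benzyl-1,3-oxazolidin-2-one | O=C1N[C@@H](Cc2ccccc2)CO1 | starting material
7 | methyl 4-chloro-4-oxobutanoate | COC(=O)CCC(=O)Cl | starting material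
8 | methyl 4-[(4S)-4-benzyl-2-oxo-1,3-oxazolidin-3-yl]-4-oxobutanoate | COC(=O)CCC(=O)N1[C@@H](Cc2ccccc2)COC1=O | intermediate
9 | methyl (3S,4R)-3-{[(4S)-4-benzyl-2-oxo-1,3-oxazolidin-3-yl]carbonyl}-4-hydroxy-6-[(PMB-oxy)methyl]hept-6-enoate | COC(=O)C[C@H](C(=O)N1[C@@H](Cc2ccccc2)COC1=O)[C@H](O)CC(=C)COCc1ccc(OC)cc1 | intermediate
10 | (4S)-4-benzyl-3-({(2R,3S)-5-oxo-2-[2-((PMB-oxy)methyl)prop-2-en-1-yl]oxolan-3-yl}carbonyl)-1,3-oxazolidin-2-one | O=C1C[C@H](C(=O)N2[C@@H](Cc3ccccc3)COC2=O)[C@@H](CC(=C)COCc2ccc(OC)cc2)O1 | intermediate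
11 | (2R,3S)-5-oxo-2-{2-[(PMB-oxy)methyl]prop-2-en-1-yl}oxolane-3-carboxylic acid | O=C1C[C@H](C(=O)O)[C@@H](CC(=C)COCc2ccc(OC)cc2)O1 | intermediate
12 | pent-4-yn-1-ol | C#CCCCO | starting material
13 | tert-butyl(dimethyl)(pent-4-yn-1-yloxy)silane | C#CCCCO[Si](C)(C)C(C)(C)C | intermediate
14 | (2R,3S)-5-oxo-2-{2-[(PMB-oxy)methyl]prop-2-en-1-yl}oxolane-3-carbonyl chloride | O=C1C[C@H](C(=O)Cl)[C@@H](CC(=C)COCc2ccc(OC)cc2)O1 | intermediate
15 | (4S,5R)-4-[6-(TBS-oxy)hex-2-ynoyl]-5-{2-[(PMB-oxy)methyl]prop-2-en-1-yl}oxolan-2-one | CC(C)(C)[Si](C)(C)OCCCC#CC(=O)[C@H]1CC(=O)O[C@@H]1CC(=C)COCc1ccc(OC)cc1 | intermediate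
16 | (4R,5R)-4-[(1S)-1-hydroxy-6-(TBS-oxy)hex-2-yn-1-yl]-5-{2-[(PMB-oxy)methyl]prop-2-en-1-yl}oxolan-2-one | CC(C)(C)[Si](C)(C)OCCCC#C[C@@H](O)[C@H]1CC(=O)O[C@@H]1CC(=C)COCc1ccc(OC)cc1 | intermediate
17 | (4S,5R)-4-[(1S)-6-(TBS-oxy)-1-(TES-oxy)hex-2-yn-1-yl]-5-{2-[(PMB-oxy)methyl]prop-2-en-1-yl}oxolan-2-one | CC(C)(C)[Si](C)(C)OCCCC#C[C@@H](O[Si](CC)(CC)CC)[C@H]1CC(=O)O[C@@H]1CC(=C)COCc1ccc(OC)cc1 | intermediate
18 | (3aS,4S,7aR)-6-[(PMB-oxy)methyl]-5-[5-(TBS-oxy)pent-1-en-2-yl]-4-(TES-oxy)-3a,4,7,7a-tetrahydro-1-benzofuran-2(3H)-one | COc1ccc(COCC2=C(C(=C)CCCO[Si](C)(C)C(C)(C)C)[C@@H](O[Si](CC)(CC)CC)[C@H]3CC(=O)O[C@@H]3C2)cc1 | intermediate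
19 | (3aS,4S,7aR)-6-[(PMB-oxy)methyl]-5-[(2S)-5-(TBS-oxy)pentan-2-yl]-4-(TES-oxy)-3a,4,7,7a-tetrahydro-1-benzofuran-2(3H)-one | COc1ccc(COCC2=C([C@@H](C)CCCO[Si](C)(C)C(C)(C)C)[C@@H](O[Si](CC)(CC)CC)[C@H]3CC(=O)O[C@@H]3C2)cc1 | intermediate
20 | (3aS,4S,7aR)-3-[(dimethylamino)methyl]-6-[(PMB-oxy)methyl]-5-[(2S)-5-(TBS-oxy)pentan-2-yl]-4-(TES-oxy)-3a,4,7,7a-tetrahydro-1-benzofuran-2(3H)-one, C3 epimers | COc1ccc(COCC2=C([C@@H](C)CCCO[Si](C)(C)C(C)(C)C)[C@@H](O[Si](CC)(CC)CC)[C@H]3C(CN(C)C)C(=O)O[C@@H]3C2)cc1 | intermediate
21 | N,N,N-trimethylammonium iodide of 20 | COc1ccc(COCC2=C([C@@H](C)CCCO[Si](C)(C)C(C)(C)C)[C@@H](O[Si](CC)(CC)CC)[C@H]3C(C[N+](C)(C)C)C(=O)O[C@@H]3C2)cc1.[I-] | intermediate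
22 | (3aS,4S,7aR)-3-methylidene-6-[(PMB-oxy)methyl]-5-[(2S)-5-(TBS-oxy)pentan-2-yl]-4-(TES-oxy)-3a,4,7,7a-tetrahydro-1-benzofuran-2(3H)-one | COc1ccc(COCC2=C([C@@H](C)CCCO[Si](C)(C)C(C)(C)C)[C@@H](O[Si](CC)(CC)CC)[C@H]3C(=C)C(=O)O[C@@H]3C2)cc1 | intermediate
23 | (3aR,4S,7aR)-4-hydroxy-5-[(2S)-5-hydroxypentan-2-yl]-3-methylidene-6-[(PMB-oxy)methyl]-3a,4,7,7a-tetrahydro-1-benzofuran-2(3H)-one | COc1ccc(COCC2=C([C@@H](C)CCCO)[C@@H](O)[C@H]3C(=C)C(=O)O[C@@H]3C2)cc1 | intermediate
24 | (4S)-4-{(3aS,4S,7aR)-4-acetoxy-3-methylidene-2-oxo-6-[(PMB-oxy)methyl]-2,3,3a,4,7,7a-hexahydro-1-benzofuran-5-yl}pentyl acetate | COc1ccc(COCC2=C([C@@H](C)CCCOC(C)=O)[C@@H](OC(C)=O)[C@H]3C(=C)C(=O)O[C@@H]3C2)cc1 | intermediate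
25 | (4S)-4-[(3aS,4S,7aR)-4-acetoxy-6-(hydroxymethyl)-3-methylidene-2-oxo-2,3,3a,4,7,7a-hexahydro-1-benzofuran-5-yl]pentyl acetate | OCC1=C([C@@H](C)CCCOC(C)=O)[C@@H](OC(C)=O)[C@H]2C(=C)C(=O)O[C@@H]2C1 | intermediate
26 | [(3aS,4S,7aR)-4-acetoxy-5-[(2S)-5-acetoxypentan-2-yl]-3-methylidene-2-oxo-2,3,3a,4,7,7a-hexahydro-1-benzofuran-6-yl]methyl 2-methylprop-2-enoate | C=C(C)C(=O)OCC1=C([C@@H](C)CCCOC(C)=O)[C@@H](OC(C)=O)[C@H]2C(=C)C(=O)O[C@@H]2C1 | target

## Step count and least certain steps

Total: 18 steps. Longest linear sequence: 16 steps (steps 1–3, 5, 6, 8–18); steps 4 and 7 are branch steps.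

Step 11 (key step).
- Risk: the methylidene may add to the alkyne with reversed orientation (ruthenium on C1′), leaving only the slow seven-membered closure.
- Risk: ethylene may turn the vinyl carbene over faster than it cyclises onto the hindered 1,1-disubstituted alkene, so the reaction stalls at an open-chain stage.
- Risk: the catalyst may decompose at the temperature a tetrasubstituted ring alkene demands.
- Fallback: the two events are separated. Starting from 17, cross enyne metathesis with ethylene under pressure (RuCl2(=CHPh)(PCy3)(H2IMes), CH2Cl2, 40 °C) is run deliberately to the 2,3-dimethylidene triene F1, for which the orientation of the first addition no longer matters. Ring A is then closed by diene metathesis between the C2=CH2 and C1=CH2 groups with a catalyst built for tetrasubstituted alkenes, RuCl2(=CH-2-iPrOC6H4)[1,3-bis(2-methylphenyl)imidazolidin-2-ylidene], in toluene at 80–100 °C with ethylene swept out. The six-membered closure should be preferred over the seven-membered one and returns the route to 18.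

Step 12.
- Risk: poor facial selectivity at C1′, because both flanks of the exocyclic alkene are encumbered (CH2OPMB at C1, the silyl ether at C3) and substrate bias may oppose the ligand.
- Risk: migration of the terminal double bond before reduction, which erodes selectivity.
- Risk: loss of the acid-labile TES group to acidic iridium hydride species.
- Fallback: hydroxyl-directed hydrogenation from the C1 side. Starting from 18, the PMB group is removed with DDQ (CH2Cl2/pH 7 buffer, 0 °C) to give the dienol F2. Hydrogenation with [Rh(nbd)(dppb)]BF4 under H2 pressure in CH2Cl2 should give the saturated-chain alcohol F3. Rhodium bound to the C1 hydroxymethyl oxygen delivers hydrogen to the alkene face turned toward C1, while the chain points away from the pseudoaxial C3 silyl ether; this combination corresponds to (S) at C1′. Re-protection with 4-methoxybenzyl 2,2,2-trichloroacetimidate and catalytic La(OTf)3 returns the route to 19.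

Step 8.
- Risk: triethylamine may dehydrochlorinate 14 to a ketene, with loss of material or epimerisation at C4.
- Risk: amine or chloride may add to the ynone, and the alkyne may homocouple.
- Fallback: an amine-free Negishi-type acylation. Starting from 13, deprotonation with nBuLi (THF, −78 °C) and transmetallation with ZnCl2 gives the alkynylzinc chloride F4. It is coupled with 14 (made as in step 8) under Pd(PPh3)4 in THF at 0 °C to return to 15; alkynylzinc reagents do not attack lactones and no base is present.

Step 15.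
- Risk: acyl migration of the lactone from the C5 oxygen to the freed cis C3 hydroxyl.
- Risk: ionisation of the allylic C3–O bond.
- Fallback: the C3 hydroxyl is never set free. Starting from 22, the PMB ether is cleaved with DDQ to the silylated allylic alcohol F5. Acylation with methacryloyl chloride, Et3N and DMAP gives the silylated methacrylate F6. Both silyl ethers are then exchanged directly for acetates with Ac2O and catalytic Cu(OTf)2 in CH2Cl2 at 0 °C, which reaches 26 without passing through a C3 alcohol.

Step 17.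
- Risk: over-oxidation of the liberated primary allylic alcohol to the enal by DDQ, made more likely if ether cleavage at this hindered position is slow.
- Fallback: the oxidation is driven through and reversed. Starting from 24, excess DDQ at rt gives the enal F7. Luche reduction (NaBH4, CeCl3·7H2O, MeOH, −78 °C) returns 25, since cerium-assisted 1,2-reduction of the aldehyde should be much faster than conjugate reduction of the α-methylene lactone at this temperature.

## Further compounds

F1 | step 11 | (4S,5R)-4-[(1S)-2,3-dimethylidene-6-(TBS-oxy)-1-(TES-oxy)hexyl]-5-{2-[(PMB-oxy)methyl]prop-2-en-1-yl}oxolan-2-one | CC(C)(C)[Si](C)(C)OCCCC(=C)C(=C)[C@@H](O[Si](CC)(CC)CC)[C@H]1CC(=O)O[C@@H]1CC(=C)COCc1ccc(OC)cc1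
F2 | step 12 | (3aS,4S,7aR)-6-(hydroxymethyl)-5-[5-(TBS-oxy)pent-1-en-2-yl]-4-(TES-oxy)-3a,4,7,7a-tetrahydro-1-benzofuran-2(3H)-one | OCC1=C(C(=C)CCCO[Si](C)(C)C(C)(C)C)[C@@H](O[Si](CC)(CC)CC)[C@H]2CC(=O)O[C@@H]2C1
F3 | step 12 | (3aS,4S,7aR)-6-(hydroxymethyl)-5-[(2S)-5-(TBS-oxy)pentan-2-yl]-4-(TES-oxy)-3a,4,7,7a-tetrahydro-1-benzofuran-2(3H)-one | OCC1=C([C@@H](C)CCCO[Si](C)(C)C(C)(C)C)[C@@H](O[Si](CC)(CC)CC)[C@H]2CC(=O)O[C@@H]2C1
F4 | step 8 | chlorido[5-(TBS-oxy)pent-1-yn-1-yl]zinc | CC(C)(C)[Si](C)(C)OCCCC#C[Zn]Cl
F5 | step 15 | (3aS,4S,7aR)-6-(hydroxymethyl)-3-methylidene-5-[(2S)-5-(TBS-oxy)pentan-2-yl]-4-(TES-oxy)-3a,4,7,7a-tetrahydro-1-benzofuran-2(3H)-one | OCC1=C([C@@H](C)CCCO[Si](C)(C)C(C)(C)C)[C@@H](O[Si](CC)(CC)CC)[C@H]2C(=C)C(=O)O[C@@H]2C1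
F6 | step 15 | [(3aS,4S,7aR)-3-methylidene-2-oxo-5-[(2S)-5-(TBS-oxy)pentan-2-yl]-4-(TES-oxy)-2,3,3a,4,7,7a-hexahydro-1-benzofuran-6-yl]methyl 2-methylprop-2-enoate | C=C(C)C(=O)OCC1=C([C@@H](C)CCCO[Si](C)(C)C(C)(C)C)[C@@H](O[Si](CC)(CC)CC)[C@H]2C(=C)C(=O)O[C@@H]2C1
F7 | step 17 | (4S)-4-[(3aS,4S,7aR)-4-acetoxy-6-formyl-3-methylidene-2-oxo-2,3,3a,4,7,7a-hexahydro-1-benzofuran-5-yl]pentyl acetate | O=CC1=C([C@@H](C)CCCOC(C)=O)[C@@H](OC(C)=O)[C@H]2C(=C)C(=O)O[C@@H]2C1
A1 | alternative 1 | 3-(benzyloxy)cyclobutan-1-one | O=C1CC(OCc2ccccc2)C1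
A2 | alternative 1 | tert-butyl(dimethyl){[(4S)-4-methyl-6-(trimethylsilyl)hex-5-yn-1-yl]oxy}silane | C[Si](C)(C)C#C[C@@H](C)CCCO[Si](C)(C)C(C)(C)C
A3 | alternative 1 | (5S)-5-(benzyloxy)-2-[(2S)-5-(TBS-oxy)pentan-2-yl]-3-(trimethylsilyl)cyclohex-2-en-1-one | C[Si](C)(C)C1=C([C@@H](C)CCCO[Si](C)(C)C(C)(C)C)C(=O)C[C@H](OCc2ccccc2)C1
A4 | alternative 2 | methyl (2Z,4S,5E)-4-(TBS-oxy)-5-[(2S)-5-(TBS-oxy)pentan-2-yl]-6-[(PMB-oxy)methyl]-8-oxo-2-[(4,4,5,5-tetramethyl-1,3,2-dioxaborolan-2-yl)methyl]octa-2,5-dienoate | O=CC/C(COCc1ccc(OC)cc1)=C(/[C@@H](C)CCCO[Si](C)(C)C(C)(C)C)[C@@H](O[Si](C)(C)C(C)(C)C)/C=C(/CB1OC(C)(C)C(C)(C)O1)C(=O)OC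
A5 | alternative 2 | methyl 2-{(1S,2S,6R)-2-(TBS-oxy)-3-[(2S)-5-(TBS-oxy)pentan-2-yl]-6-hydroxy-4-[(PMB-oxy)methyl]cyclohex-3-en-1-yl}prop-2-enoate | COc1ccc(COCC2=C([C@@H](C)CCCO[Si](C)(C)C(C)(C)C)[C@@H](O[Si](C)(C)C(C)(C)C)[C@@H](C(=C)C(=O)OC)[C@H](O)C2)cc1
A6 | alternative 3 | methyl (2E,4R,6E)-2-(acetoxymethyl)-4-(TBS-oxy)-7-[(2S)-5-(TBS-oxy)pentan-2-yl]-6-[(PMB-oxy)methyl]-8-oxoocta-2,6-dienoate | O=C/C([C@@H](C)CCCO[Si](C)(C)C(C)(C)C)=C(/COCc1ccc(OC)cc1)C[C@@H](O[Si](C)(C)C(C)(C)C)/C=C(\COC(C)=O)C(=O)OC
A7 | alternative 3 | methyl 2-{(1S,6R)-6-(TBS-oxy)-3-[(2S)-5-(TBS-oxy)pentan-2-yl]-4-[(PMB-oxy)methyl]-2-oxocyclohex-3-en-1-yl}prop-2-enoate | COc1ccc(COCC2=C([C@@H](C)CCCO[Si](C)(C)C(C)(C)C)C(=O)[C@@H](C(=C)C(=O)OC)[C@H](O[Si](C)(C)C(C)(C)C)C2)cc1
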